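Readings and results were computed on assumed constants.

Late in the alpha run X stops rising, at 84.2 % after 25.0 min and 85.7 % after 60.0 min, with G charged at 12 equiv on Q, which is 6.00 times the racemate if one G serves one substrate.

| flask | Q | L | G | E | Z | remark | time |
|---|---|---|---|---|---|---|---|
| theta | 16 mM | 16 mM | 1.8 equiv | 11 mol% | 5 mol% | run made earlier |  |
| alpha | 16 mM | 16 mM | 12 equiv | 11 mol% | 5 mol% | run made earlier |  |
| delta | 16 mM | 16 mM | 2 equiv | 5.2 mol% | 5 mol% | run made earlier |  |
| dawn | 16 mM | 16 mM | 1.30 equiv | 8 mol% | 5 mol% |  | 1.0 h |
| autumn | 16 mM | 16 mM | 6.00 equiv | 11 mol% | 5 mol% |  | 1.0 h |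
| winter | 16 mM | 16 mM | 3.00 equiv | 11 mol% | 1.2 mol% |  | 1.0 h |
| spring | 16 mM | 16 mM | 8.00 equiv | 3 mol% | 5 mol% |  | 1.0 h |
| noon | 16 mM | 16 mM | 2.00 equiv | 11 mol% | 5 mol% |  | 1.0 h |

- theta (time / min: X / %): 3.00: 9.8; 10.0: 26.9; 15.0: 32.1; 25.0: 43.1; 40.0: 50.6; 50.0: 58.2; 60.0: 60.7
- alpha (time / min: X / %): 5.00: 64.2; 8.00: 75.1; 12.0: 80.0; 15.0: 84.2; 25.0: 84.2; 40.0: 85.5; 60.0: 85.7
- delta (time / min: X / %): 5.00: 10.4; 10.0: 19.0; 15.0: 25.2; 30.0: 38.8; 60.0: 52.5

(each reading ± 1 percentage point)

- E is single-handed; Q and L are mirror images of each other, charged as a racemate, each of them at the stated concentration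
- no earlier run changes the charge of Z; that part of a forecast is a guess

* the flasks put in order of amount of X, in percent of the Q and L together charged, best first, at 1.0 h (dawn / autumn / winter / spring / noon)
* the amount of X, in percent of the Q and L together charged of the flask you put first, at 1.0 h
* the amount of X, in percent of the Q and L together charged of the flask you put last, at 1.0 h

The reckoning here reads that plateau as the racemate used up, with Z keeping Q and L level, as in a dynamic kinetic resolution, and with part of the turnover ending in something other than X. That gives the X yield per G spent, the fraction of spent G that appears as X, 85.7 %, a reading with its scatter. Multiplied by the fraction of G used and by G's charge as a fraction of the racemate, it gives, by this reckoning, X in a flask where G is the limiting reagent.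

For dawn, G is 65.0 % of the racemate, so its ceiling is 55.7 %, lower than 85.7 %. The other flasks hold more G than dawn. By this reckoning dawn's X stays under 55.7 % however long it stands, lower than 85.7 %, so the next charge to try for a yield near 85.7 % is one with more G, and autumn is taken here. Autumn has half the G of alpha at the same E and Z. If rate follows G, it needs about 30.0 min to reach alpha's 84.2 %, well within 1.0 h, so this reckoning puts autumn near 85.7 %.

The forecast gives autumn > spring > noon > winter > dawn, with 82 % first and 45 % last, on the ground that “Final yield therefore depends on how fast Q is drained while Z lives”. Its top is lower than this reckoning's, and it reads alpha's plateau as the death of Z.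

The flasks give autumn > spring > winter > noon > dawn, with 84.8 % first and 43.7 % last.

    G + E + Q → E + X (k = 46.0 /M²/s)
    G + E + L → E + J (k = 8.10 /M²/s)
    Q + Z ⇌ L + Z, rate k3*[Z]*[Q] forward; the back reaction follows from the equilibrium constant (k = 210 /M/s)
    2 E ⇌ D, settled at all times (K = 420 /M)

Autumn has come to rest by 1.00 h: Q stands at 0.0801 %, and a longer run leaves its X where it is. Dawn has not. It still holds 20.9 % of its G, and by 10.0 h G is down to 0.00745 % while X climbs to 55.3 %, against the ceiling of 55.7 %, with Q and L at 17.5 % each and Z at 100 %. Winter and noon also still move, to 84.8 % and 82.3 % of X at that time.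

Dawn read at 1.5 h has 12.1 % of its G left, so the yield per G gives 49.0 % of X. That flask holds 48.6 %.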